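**Strategy.** The route cuts ring A at C4–C5 and C1–C10. This divides the drimane core into a six-carbon isopropenyl aldehyde and a 2-methylcyclohexenone that becomes ring B. The feature exploited is C5, the ring-fusion methine wedged between quaternary C4 and quaternary C10, with the C6 oxygen beside it. In one operation an iron-hydride-generated tertiary C4 radical adds to C5 anti to the C6 silyl ether. The resulting C10 enolate then closes ring A on the aldehyde, so both quaternary carbons are created together. The precursors are (S)-4-silyloxy-2-methylcyclohexenone and (R)-3-silyloxy-4-methylpent-4-enal. Afterwards C1 is deoxygenated, C5 is inverted through the C6 ketone, and C8-methyl, C11 and the enone are grown from the C9 ketone.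

Key step: step 10

Numbering remark: bicyclic compounds carry drimane numbers (ring A C1–C5 and C10, ring B C5–C10, C11 the carbon on C9). "Cis/trans to Me-10" gives the relative configuration and the SMILES gives the absolute configuration. The target is (5S,9R,10S): trans-fused, with CH2OAr equatorial and cis to Me-10.

Assumption: the lipase of step 3 follows the usual size rule for secondary carbinols (carbonyl flank large), so the (S)-acetate is the slow-reacting antipode.

## Route

Step 1
Reactants: 1 2-methylcyclohexane-1,3-dione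
Product: 2 3-ethoxy-2-methylcyclohex-2-en-1-one
Conditions: EtOH, TsOH·H2O (cat.), toluene, reflux, Dean–Stark
Reagents that add atoms: ethanol, CCO
Why: Acid-catalysed enol etherification (vinylogous ester formation) of a symmetrical 1,3-dione can give only one product and is driven by azeotropic removal of water.

Step 2
Reactants: 2 3-ethoxy-2-methylcyclohex-2-en-1-one
Product: 3 (±)-6-acetoxy-3-ethoxy-2-methylcyclohex-2-en-1-one
Conditions: Mn(OAc)3·2H2O, benzene, reflux, Dean–Stark
Reagents that add atoms: manganese triacetate, CC(=O)[O-].CC(=O)[O-].CC(=O)[O-].[Mn+3]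
Why: Alpha'-acetoxylation of an enone with trivalent manganese: C6 is the only enolisable carbon next to the carbonyl, so oxidation of the manganese enolate and acetate transfer occur there and give the racemic acetate.

Step 3
Reactants: 3 (±)-6-acetoxy-3-ethoxy-2-methylcyclohex-2-en-1-one
Product: 4 (S)-6-acetoxy-3-ethoxy-2-methylcyclohex-2-en-1-one
Conditions: Amano lipase PS, aq. KH2PO4/K2HPO4 buffer (pH 7), MTBE, rt, stopped just past half conversion
Reagents that add atoms: none
Why: Lipase-catalysed kinetic resolution by ester hydrolysis: the enzyme cleaves the (R)-acetate faster, so the (S)-acetate is recovered enantioenriched once conversion has passed one half and is easily separated from the more polar alcohol.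

Step 4
Reactants: 4 (S)-6-acetoxy-3-ethoxy-2-methylcyclohex-2-en-1-one
Product: 6 (S)-4-hydroxy-2-methylcyclohex-2-en-1-one, via enol ether diol 5 (not isolated)
Conditions: LiAlH4, Et2O, 0 °C; then 1 M HCl, THF, 0 °C
Reagents that add atoms: none
Why: Stork–Danheiser carbonyl transposition: hydride reduces the vinylogous ester carbonyl and the acetate, and dilute acid then ionises the allylic alcohol and hydrolyses the enol ether, so the carbonyl moves to the former C3 while the untouched carbinol carbon ends up gamma to it with its (S) configuration retained.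

Step 5
Reactants: 6 (S)-4-hydroxy-2-methylcyclohex-2-en-1-one
Product: 7 (S)-2-methyl-4-(triethylsilyloxy)cyclohex-2-en-1-one
Conditions: TESCl, imidazole, CH2Cl2, 0 °C
Reagents that add atoms: chlorotriethylsilane, CC[Si](Cl)(CC)CC
Why: Standard silylation of a secondary allylic alcohol; triethylsilyl is chosen because it can later be removed beside a hindered tert-butyldimethylsilyl ether.

Step 6
Reactants: 8 ethyl acetate; 9 2-methylacrolein
Product: 11 (±)-ethyl 3-hydroxy-4-methylpent-4-enoate, via lithium enolate 10 (not isolated)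
Conditions: LiN(i-Pr)2, THF, −78 °C; then 9, −78 °C; H2O quench
Reagents that add atoms: none
Why: Acetate aldol addition: the preformed lithium enolate adds 1,2 to the enal at low temperature and gives the racemic allylic alcohol.

Step 7
Reactants: 11 (±)-ethyl 3-hydroxy-4-methylpent-4-enoate
Product: 12 ethyl (R)-3-hydroxy-4-methylpent-4-enoate
Conditions: Ti(Oi-Pr)4 (10 mol %), L-(+)-diisopropyl tartrate (12 mol %), t-BuOOH (0.6 equiv), 4 Å molecular sieves, CH2Cl2, −20 °C
Reagents that add atoms: none
Why: Sharpless kinetic resolution: with the L-(+)-tartrate the (S)-allylic alcohol is epoxidised much faster than its antipode, a sense fixed by the tartrate mnemonic, so the (R)-alcohol is recovered unchanged.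

Step 8
Reactants: 12 ethyl (R)-3-hydroxy-4-methylpent-4-enoate
Product: 13 ethyl (R)-3-(tert-butyldimethylsilyloxy)-4-methylpent-4-enoate
Conditions: TBSCl, imidazole, DMF, rt
Reagents that add atoms: tert-butylchlorodimethylsilane, CC(C)(C)[Si](C)(C)Cl
Why: Standard silylation; the robust ether keeps C3 at the alcohol level, because a C3 ketone would turn the isopropenyl group into an electron-poor enone unfit for hydrogen-atom transfer.

Step 9
Reactants: 13 ethyl (R)-3-(tert-butyldimethylsilyloxy)-4-methylpent-4-enoate
Product: 14 (R)-3-(tert-butyldimethylsilyloxy)-4-methylpent-4-enal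
Conditions: i-Bu2AlH (1.05 equiv), CH2Cl2, −78 °C; H2O quench
Reagents that add atoms: none
Why: Partial ester reduction with i-Bu2AlH: the tetrahedral aluminium acetal survives at −78 °C and releases the aldehyde only on quench, and the neutral conditions avoid beta-elimination of the silyloxy group.

Step 10
Reactants: 7 (S)-2-methyl-4-(triethylsilyloxy)cyclohex-2-en-1-one; 14 (R)-3-(tert-butyldimethylsilyloxy)-4-methylpent-4-enal
Product: 16 cis-fused (1S,3R,5S,6S,10S)-1-hydroxy-3-(tert-butyldimethylsilyloxy)-6-(triethylsilyloxy)-4,4,10-trimethyldecalin-9-one, via iron enolate 15 (not isolated)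
Conditions: 7 (2 equiv), 14 (1 equiv), Fe(acac)3 (30 mol %), PhSiH3 (2.5 equiv), degassed EtOH, 0 °C → rt
Reagents that add atoms: none
Why: The trivalent iron hydride formed from Fe(acac)3 and PhSiH3 passes a hydrogen atom to the terminal CH2 of the electron-rich isopropenyl group of 14, the nucleophilic tertiary C4 radical adds in Giese fashion to C5 (the beta-carbon of 7), and divalent iron reduces the alpha-keto radical to iron enolate 15, which attacks the tethered aldehyde (radical–polar crossover). The closest known reaction type is the iron-hydride-initiated reductive olefin–enone coupling terminated by an aldol addition, already applied to gamma,delta-unsaturated aldehydes and 2-methylcycloalkenones. Ring A closes by a 6-(enolexo)-exo-trig aldol addition at C10. C5 is controlled by the C6 silyl ether, which blocks its own face so that C4 enters anti; C10 is controlled by the tether, since A(1,2) strain with the C10 methyl tips the bulky C5 side chain pseudoaxial and C1 can reach only the face that the chain occupies, hence the cis fusion; C1 is controlled by a closed, metal-bridged chair transition state with the C3 silyl ether equatorial, which puts the hydroxyl cis to Me-10. The step needs hydrogen-atom transfer to the 1,1-disubstituted alkene rather than to the electron-poor trisubstituted enone, which the polarity match secures, and it needs aldol closure faster than enolate protonation, which the six-membered transition state and the unhindered aldehyde secure.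

Step 11
Reactants: 16 cis-fused 1-hydroxy ketone
Product: 17 C1 O-(imidazol-1-ylthiocarbonyl) derivative of 16
Conditions: 1,1'-thiocarbonyldiimidazole, DMAP (cat.), toluene, 80 °C
Reagents that add atoms: 1,1'-thiocarbonyldiimidazole, S=C(n1ccnc1)n1ccnc1
Why: Thioacylation, the first half of a Barton–McCombie deoxygenation, proceeds without forming the C1 alkoxide and so avoids retro-aldol opening of the beta-hydroxy ketone.

Step 12
Reactants: 17 C1 thiocarbonylimidazolide
Product: 18 cis-fused 3-(tert-butyldimethylsilyloxy)-6-(triethylsilyloxy)-4,4,10-trimethyldecalin-9-one (C1 now CH2)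
Conditions: Bu3SnH (0.3 M), AIBN (cat.), toluene, 100 °C
Reagents that add atoms: none
Why: Barton–McCombie deoxygenation: stannyl radical addition to sulfur releases the secondary C1 radical, which the concentrated stannane traps before a 1,2-acyl shift through the C9 carbonyl can compete.

Step 13
Reactants: 18 cis-fused C9 ketone
Product: 20 cis-fused 8-methyl ketone (Me-8 cis to Me-10), via lithium enolate 19 (not isolated)
Conditions: LiN(i-Pr)2, THF, −78 °C; then MeI, DMPU, −78 → −20 °C
Reagents that add atoms: iodomethane, CI
Why: Enolate alkylation: C10 is quaternary, so the ketone enolises only towards C8, and iodomethane enters on the convex face of the cis-decalin (the face of H-5 and Me-10), a provisional stereocentre that is re-set in step 16 and erased in step 21.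

Step 14
Reactants: 20 cis-fused 8-methyl ketone
Product: 21 cis-fused 6-hydroxy-8-methyl ketone
Conditions: HF·pyridine, pyridine, THF, 0 °C
Reagents that add atoms: none
Why: Selective desilylation: buffered fluoride cleaves the triethylsilyl ether far faster than the neopentyl tert-butyldimethylsilyl ether at C3.

Step 15
Reactants: 21 cis-fused 6-hydroxy-8-methyl ketone
Product: 22 cis-fused 3-(tert-butyldimethylsilyloxy)-4,4,8,10-tetramethyldecalin-6,9-dione
Conditions: Dess–Martin periodinane, CH2Cl2, rt
Reagents that add atoms: none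
Why: Dess–Martin oxidation converts the hindered secondary alcohol into the ketone under near-neutral conditions and thereby makes H-5 acidic.

Step 16
Reactants: 22 cis-fused 6,9-dione
Product: 23 trans-fused (3R,5R,8S,10R)-3-(tert-butyldimethylsilyloxy)-4,4,8,10-tetramethyldecalin-6,9-dione (H-5 and Me-8 both trans to Me-10)
Conditions: NaOMe (0.2 equiv), MeOH, 40 °C, argon; chromatography, cis fraction resubmitted
Reagents that add atoms: none
Why: Base-mediated epimerisation under thermodynamic control: only C5 and C8 carry exchangeable hydrogens (C4 and C10 are quaternary), and the trans-fused chair–chair dione with both ring A bonds and the C8 methyl equatorial on ring B should accumulate because either chair form of the cis isomer must hold C1 or the tert-alkyl C4 axial; the isomers are separable and the cis fraction is recycled.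

Step 17
Reactants: 23 trans-fused 6,9-dione
Product: 25 trans-fused 3,6-bis(tert-butyldimethylsilyloxy)-4,4,8,10-tetramethyl-Δ6-octalin-9-one, via lithium enolate 24 (not isolated)
Conditions: LiN(SiMe3)2 (1.1 equiv), THF, −78 °C; then TBSOTf, −78 °C
Reagents that add atoms: tert-butyldimethylsilyl triflate, CC(C)(C)[Si](C)(C)OS(=O)(=O)C(F)(F)F
Why: Kinetic enolisation and O-silylation: C7 is the only methylene next to a carbonyl (C5 and C8 are hindered methines), so the amide base removes its axial hydrogen, and the enol silane masks C6, locks C5 and serves as the handle for step 21.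

Step 18
Reactants: 25 enol silane ketone
Product: 26 9-methylene compound (C9=C11H2)
Conditions: Cp2TiMe2 (3 equiv), toluene, 75 °C, dark
Reagents that add atoms: dimethyltitanocene, C[Ti](C)(C1C=CC=C1)C1C=CC=C1
Why: Petasis methylenation: thermally generated Cp2Ti=CH2 is small and non-basic, so it olefinates the hindered C9 ketone without enolising the doubly activated C8–H or touching the enol silane.

Step 19
Reactants: 26 9-methylene compound
Product: 28 C11 primary alcohol (CH2OH equatorial and cis to Me-10; H-9 trans to Me-10), via C11 borane 27 (not isolated)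
Conditions: 9-BBN-H, THF, 50 °C; then 30 % H2O2, aq. NaOAc, 0 °C → rt
Reagents that add atoms: hydrogen peroxide, OO
Why: Hydroboration–oxidation: 9-BBN-H reacts with the 1,1-disubstituted methylene far faster than with the hindered trisubstituted enol silane, places boron on C11 and delivers hydrogen to C9 from the face opposite the axial C10 methyl, which sets C9.

Step 20
Reactants: 28 C11 primary alcohol; 29 umbelliferone (7-hydroxycoumarin)
Product: 30 C11 umbelliferyl ether of 28
Conditions: PPh3, DIAD, THF, 0 °C → rt
Reagents that add atoms: none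
Why: Mitsunobu etherification: the primary alcohol is activated as its oxyphosphonium salt and displaced by the acidic 7-hydroxyl of the coumarin under neutral conditions that spare the enol silane, no stereocentre being involved.

Step 21
Reactants: 30 C11 umbelliferyl ether
Product: 31 3-(tert-butyldimethylsilyloxy)drim-7-en-6-one umbelliferyl ether
Conditions: Pd(OAc)2 (1.1 equiv), MeCN, rt → 40 °C
Reagents that add atoms: none
Why: Saegusa–Ito oxidation: divalent palladium replaces silicon to give the C7 palladium enolate, whose only beta-hydrogen sits on C8, so syn elimination gives the C7–C8 enone under non-basic conditions that cannot trigger vinylogous loss of the aryloxide or epimerise C5 and C9.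

Step 22
Reactants: 31 silyl-protected enone
Product: 32 3-hydroxydrim-7-en-6-one umbelliferyl ether
Conditions: HF·pyridine, MeCN, rt
Reagents that add atoms: none
Why: Acidic fluoride desilylation frees the hindered equatorial C3 alcohol, basic fluoride sources being avoided because deprotonation at C9 would expel the aryloxide.

Step 23
Reactants: 32 3-hydroxy enone
Product: 33 epi-conferdione
Conditions: Dess–Martin periodinane, CH2Cl2, 0 °C → rt
Reagents that add atoms: none
Why: Dess–Martin oxidation of the secondary alcohol gives the C3 ketone under near-neutral conditions that leave the trans ring fusion, C9 and the coumarin untouched.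

## Compound list

1 | 2-methylcyclohexane-1,3-dione | CC1C(=O)CCCC1=O | starting material
2 | 3-ethoxy-2-methylcyclohex-2-en-1-one | CCOC1=C(C)C(=O)CCC1 | intermediate
3 | (±)-6-acetoxy-3-ethoxy-2-methylcyclohex-2-en-1-one | CCOC1=C(C)C(=O)C(OC(C)=O)CC1 | intermediate
4 | (S)-6-acetoxy-3-ethoxy-2-methylcyclohex-2-en-1-one | CCOC1=C(C)C(=O)[C@@H](OC(C)=O)CC1 | intermediate
5 | (6S)-3-ethoxy-2-methylcyclohex-2-ene-1,6-diol, epimers at C1 (not isolated) | CCOC1=C(C)C(O)[C@@H](O)CC1 | intermediate
6 | (S)-4-hydroxy-2-methylcyclohex-2-en-1-one | CC1=C[C@@H](O)CCC1=O | intermediate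
7 | (S)-2-methyl-4-(triethylsilyloxy)cyclohex-2-en-1-one | CC1=C[C@@H](O[Si](CC)(CC)CC)CCC1=O | intermediate
8 | ethyl acetate | CCOC(C)=O | starting material
9 | 2-methylacrolein | CC(=C)C=O | starting material
10 | lithium enolate of ethyl acetate (not isolated) | C=C(OCC)O[Li] | intermediate
11 | (±)-ethyl 3-hydroxy-4-methylpent-4-enoate | CCOC(=O)CC(O)C(C)=C | intermediate
12 | ethyl (R)-3-hydroxy-4-methylpent-4-enoate | CCOC(=O)C[C@@H](O)C(C)=C | intermediate
13 | ethyl (R)-3-(tert-butyldimethylsilyloxy)-4-methylpent-4-enoate | CCOC(=O)C[C@@H](O[Si](C)(C)C(C)(C)C)C(C)=C | intermediate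
14 | (R)-3-(tert-butyldimethylsilyloxy)-4-methylpent-4-enal | O=CC[C@@H](O[Si](C)(C)C(C)(C)C)C(C)=C | intermediate
15 | iron enolate of the C4–C5 adduct, drawn as the free enolate anion (not isolated) | CC1=C([O-])CC[C@H](O[Si](CC)(CC)CC)[C@H]1C(C)(C)[C@H](O[Si](C)(C)C(C)(C)C)CC=O | intermediate
16 | cis-fused (1S,3R,5S,6S,10S)-1-hydroxy-3-(TBSO)-6-(TESO)-4,4,10-trimethyldecalin-9-one; H-5, OH-1, OTBS-3 and OTES-6 all cis to Me-10 | O=C1CC[C@H](O[Si](CC)(CC)CC)[C@H]2C(C)(C)[C@H](O[Si](C)(C)C(C)(C)C)C[C@H](O)[C@@]12C | intermediate
17 | C1 O-(imidazol-1-ylthiocarbonyl) derivative of 16 | O=C1CC[C@H](O[Si](CC)(CC)CC)[C@H]2C(C)(C)[C@H](O[Si](C)(C)C(C)(C)C)C[C@H](OC(=S)n3ccnc3)[C@@]12C | intermediate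
18 | cis-fused 3-(TBSO)-6-(TESO)-4,4,10-trimethyldecalin-9-one | O=C1CC[C@H](O[Si](CC)(CC)CC)[C@H]2C(C)(C)[C@H](O[Si](C)(C)C(C)(C)C)CC[C@@]12C | intermediate
19 | lithium C8=C9 enolate of 18 (not isolated) | [Li]OC1=CC[C@H](O[Si](CC)(CC)CC)[C@H]2C(C)(C)[C@H](O[Si](C)(C)C(C)(C)C)CC[C@@]12C | intermediate
20 | cis-fused 3-(TBSO)-6-(TESO)-4,4,8,10-tetramethyldecalin-9-one, Me-8 cis to Me-10 | O=C1[C@H](C)C[C@H](O[Si](CC)(CC)CC)[C@H]2C(C)(C)[C@H](O[Si](C)(C)C(C)(C)C)CC[C@@]12C | intermediate
21 | cis-fused 6-hydroxy-3-(TBSO)-4,4,8,10-tetramethyldecalin-9-one | O=C1[C@H](C)C[C@H](O)[C@H]2C(C)(C)[C@H](O[Si](C)(C)C(C)(C)C)CC[C@@]12C | intermediate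
22 | cis-fused 3-(TBSO)-4,4,8,10-tetramethyldecalin-6,9-dione | O=C1[C@H](C)CC(=O)[C@H]2C(C)(C)[C@H](O[Si](C)(C)C(C)(C)C)CC[C@@]12C | intermediate
23 | trans-fused (3R,5R,8S,10R)-3-(TBSO)-4,4,8,10-tetramethyldecalin-6,9-dione | O=C1[C@@H](C)CC(=O)[C@@H]2C(C)(C)[C@H](O[Si](C)(C)C(C)(C)C)CC[C@@]12C | intermediate
24 | lithium C6=C7 enolate of 23 (not isolated) | O=C1[C@@H](C)C=C(O[Li])[C@@H]2C(C)(C)[C@H](O[Si](C)(C)C(C)(C)C)CC[C@@]12C | intermediate
25 | trans-fused 3,6-bis(TBSO)-4,4,8,10-tetramethyl-Δ6-octalin-9-one | O=C1[C@@H](C)C=C(O[Si](C)(C)C(C)(C)C)[C@@H]2C(C)(C)[C@H](O[Si](C)(C)C(C)(C)C)CC[C@@]12C | intermediate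
26 | 9-methylene analogue of 25 | C=C1[C@@H](C)C=C(O[Si](C)(C)C(C)(C)C)[C@@H]2C(C)(C)[C@H](O[Si](C)(C)C(C)(C)C)CC[C@@]12C | intermediate
27 | C11 9-borabicyclo[3.3.1]nonan-9-yl adduct of 26 (not isolated) | C(B1C2CCCC1CCC2)[C@@H]3[C@@H](C)C=C(O[Si](C)(C)C(C)(C)C)[C@@H]4C(C)(C)[C@H](O[Si](C)(C)C(C)(C)C)CC[C@@]34C | intermediate
28 | C11 primary alcohol, CH2OH cis to Me-10 | OC[C@@H]1[C@@H](C)C=C(O[Si](C)(C)C(C)(C)C)[C@@H]2C(C)(C)[C@H](O[Si](C)(C)C(C)(C)C)CC[C@@]12C | intermediate
29 | umbelliferone (7-hydroxycoumarin) | O=c1ccc2ccc(O)cc2o1 | starting material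
30 | C11 umbelliferyl ether of 28 | O=c1ccc2ccc(OC[C@@H]3[C@@H](C)C=C(O[Si](C)(C)C(C)(C)C)[C@@H]4C(C)(C)[C@H](O[Si](C)(C)C(C)(C)C)CC[C@@]34C)cc2o1 | intermediate
31 | 3-(TBSO)drim-7-en-6-one umbelliferyl ether | O=c1ccc2ccc(OC[C@@H]3C(C)=CC(=O)[C@@H]4C(C)(C)[C@H](O[Si](C)(C)C(C)(C)C)CC[C@@]34C)cc2o1 | intermediate
32 | 3-hydroxydrim-7-en-6-one umbelliferyl ether | O=c1ccc2ccc(OC[C@@H]3C(C)=CC(=O)[C@@H]4C(C)(C)[C@H](O)CC[C@@]34C)cc2o1 | intermediate
33 | epi-conferdione, (5S,9R,10S) | CC1=CC(=O)[C@@H]2C(C)(C)C(=O)CC[C@@]2(C)[C@@H]1COc1ccc2ccc(=O)oc2c1 | target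

## Step count

Total step count: 23.
Longest linear sequence: 19 (steps 1–5 and 10–23).

## Steps most likely to fail

**Step 10.**
- What may go wrong: the tertiary radical may simply be reduced, or the enolate may be protonated before the second bond forms, because a quaternary carbon has to be joined to a hindered ring carbon.
- The fallback sets out from 7 and 13 and comes back at 16. It separates the radical phase from the polar phase.
- The same iron-hydride coupling is run with ester 13, which cannot undergo aldol closure, and gives the Giese adduct keto ester F1.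
- Me3SiI with (Me3Si)2NH converts the ketone into the more substituted trimethylsilyl enol ether F2.
- i-Bu2AlH at −78 °C reduces the ester to the enol silane aldehyde F3.
- BF3·OEt2 at −78 °C then closes ring A by an intramolecular Mukaiyama aldol addition. The tether again enforces the cis fusion, and aqueous work-up gives 16.

**Step 16.**
- What may go wrong: the inversion may be incomplete, because the angular methyl narrows the energy gap between the two ring fusions and the hindered H-5 exchanges slowly. The equilibrium may therefore stall at a mixture.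
- The fallback sets out from 22 and comes back at 25. It replaces thermodynamic control by kinetic control.
- IBX in DMSO at 70 °C dehydrogenates the only available position, C7–C8, to the cis-enedione F4, in which H-5 is the sole alpha-hydrogen on the ring.
- LiN(SiMe3)2 at −78 °C gives the lithium dienolate F5.
- Inverse addition to cold AcOH/THF protonates C5 from the face opposite the C10 methyl and the axial C4 methyl, giving the trans-enedione F6.
- Hydrogenation (H2, Pd/C, EtOAc) from the same open face gives the 8-epimeric trans-dione F7.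
- The conditions of step 17 lead through the lithium enolate F8 to the 8-epimeric enol silane F9.
- DBU in toluene then epimerises C8. Its hydrogen is both alpha to the C9 ketone and allylic, and C5 is locked at this stage. Relief of the 1,3-diaxial methyl pair drives the change to 25.

**Step 18.**
- What may go wrong: there may be no addition at a carbonyl flanked by the quaternary C10 and the C8 methine, or the titanium carbene may decay thermally before it reacts.
- The fallback sets out from 25 and comes back at 28, bypassing step 19. It homologates C9 through an epoxide.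
- Dimethylsulfonium methylide (Me3SI, NaH, DMSO/THF, 0 °C) is a smaller nucleophile. It adds axially from the face opposite the C10 methyl and closes to the spiro-epoxide F10, with its oxygen cis to Me-10.
- MgBr2·OEt2 opens the tertiary C9–O bond with a 1,2-hydride shift anti to the departing oxygen (Meinwald rearrangement) and gives the equatorial C9 aldehyde F11.
- NaBH4 in EtOH at 0 °C gives 28.

## Further compounds

F1 | step 10 | Giese adduct keto ester (side chain trans to OTES-6 and to Me-10) | C[C@@H]1C(=O)CC[C@H](O[Si](CC)(CC)CC)[C@H]1C(C)(C)[C@H](O[Si](C)(C)C(C)(C)C)CC(=O)OCC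
F2 | step 10 | C9=C10 trimethylsilyl enol ether of F1 | CC1=C(O[Si](C)(C)C)CC[C@H](O[Si](CC)(CC)CC)[C@H]1C(C)(C)[C@H](O[Si](C)(C)C(C)(C)C)CC(=O)OCC
F3 | step 10 | enol silane aldehyde | CC1=C(O[Si](C)(C)C)CC[C@H](O[Si](CC)(CC)CC)[C@H]1C(C)(C)[C@H](O[Si](C)(C)C(C)(C)C)CC=O
F4 | step 16 | cis-fused 3-(TBSO)-4,4,8,10-tetramethyl-Δ7-octalin-6,9-dione | O=C1C(C)=CC(=O)[C@H]2C(C)(C)[C@H](O[Si](C)(C)C(C)(C)C)CC[C@@]12C
F5 | step 16 | lithium C5=C6 dienolate of F4 | O=C1C(C)=CC(O[Li])=C2C(C)(C)[C@H](O[Si](C)(C)C(C)(C)C)CC[C@@]12C
F6 | step 16 | trans-fused 3-(TBSO)-4,4,8,10-tetramethyl-Δ7-octalin-6,9-dione | O=C1C(C)=CC(=O)[C@@H]2C(C)(C)[C@H](O[Si](C)(C)C(C)(C)C)CC[C@@]12C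
F7 | step 16 | 8-epimer of 23 (Me-8 axial, cis to Me-10) | O=C1[C@H](C)CC(=O)[C@@H]2C(C)(C)[C@H](O[Si](C)(C)C(C)(C)C)CC[C@@]12C
F8 | step 16 | lithium C6=C7 enolate of F7 | O=C1[C@H](C)C=C(O[Li])[C@@H]2C(C)(C)[C@H](O[Si](C)(C)C(C)(C)C)CC[C@@]12C
F9 | step 16 | 8-epimer of 25 | O=C1[C@H](C)C=C(O[Si](C)(C)C(C)(C)C)[C@@H]2C(C)(C)[C@H](O[Si](C)(C)C(C)(C)C)CC[C@@]12C
F10 | step 18 | C9 spiro-epoxide of 25 (oxygen cis to Me-10) | C1O[C@@]12[C@@H](C)C=C(O[Si](C)(C)C(C)(C)C)[C@@H]3C(C)(C)[C@H](O[Si](C)(C)C(C)(C)C)CC[C@@]23C
F11 | step 18 | C9 carbaldehyde (CHO equatorial, cis to Me-10) | O=C[C@@H]1[C@@H](C)C=C(O[Si](C)(C)C(C)(C)C)[C@@H]2C(C)(C)[C@H](O[Si](C)(C)C(C)(C)C)CC[C@@]12C
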